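The route rests on building both resorcinol rings (ring D on the C3 ketone, ring E closing the C5 side chain) instead of attaching them. In each, C1′ carries the ketone while oxygen sits on C2′ (ortho) and C4′ (para). This is the pattern that 1,1-dimethoxy-3-(trimethylsilyloxy)butadiene writes onto an ethynyl ketone: diene C4 bonds to the terminal alkyne carbon, diene C1 to the acyl-bearing carbon. A twofold Diels–Alder/methanol-loss cascade thus forms four C–C bonds and two arenes in one neutral operation, leaving C2 and C3 untouched. Its precursor is the trans-(2S,3S) dihydrobenzofuran core with a MOM-capped C2 aryl group and ethynyl ketones on C3 and on the C5 ethylene tether.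

Key step: step 10

Ring labels:
- Ring A is the benzo ring.
- Ring B is the dihydrofuran O1–C2–C3–C3a–C7a.
- Ring C is the aryl group on C2.
- Rings D and E are defined above.

Design points:
- **Side-chain saturation.** The 8–5′ dehydrodimer of a p-coumarate carries an (E)-acrylate on C5, whereas the target has a saturated C5–CH2CH2–C(=O) tether. The alkene is therefore hydrogenated in step 5.
- **Protecting C3–H.** C3–H is alpha to a carbonyl and beta to the ring B aryloxy oxygen, so an enolate there can expel phenoxide (E1cB) and erase both stereocentres. For this reason the route uses benzyl esters (removed by H2, never by hydroxide), carbonyldiimidazole activation, a weakly basic acetylide and a neutral cycloaddition.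
- **Choice of diene.** The only methyl ether this diene creates lies ortho to a ketone, where chelation makes it cleavable. The para oxygen emerges as a labile silyl ether.
- **CIP check.** At C3 the order is acyl carbon > C2 > C3a > H. At C2 it is O1 > ring C carbon > C3 > H. This order holds in every resolved compound, so the descriptor stays (2S,3S) throughout, and (2S,3S) is the trans isomer.
- **Purity control.** Enantiomeric purity is to be re-checked on the chiral phase of step 3 after steps 7, 10 and 11.
- **Assumption.** The elution order of the two antipodes in step 3 cannot be predicted, so the (2S,3S) fraction is identified by electronic circular dichroism before it is carried on.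

Step 1
Reactants: 1 p-coumaric acid
Product: 2 benzyl (E)-3-(4-hydroxyphenyl)prop-2-enoate (benzyl p-coumarate)
Conditions: BnBr (1.05 equiv), KHCO3 (1.2 equiv), DMF, 40 °C
Reagents that add atoms: benzyl bromide, BrCc1ccccc1
Why: SN2 O-alkylation of a carboxylate (benzyl esterification): KHCO3 ionises only the carboxylic acid and leaves the far less acidic phenol protonated, so benzyl bromide esterifies selectively, and the benzyl group is chosen because it can later leave under hydrogen instead of hydroxide.

Step 2
Reactants: 2 benzyl p-coumarate (two molecules)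
Product: 4 racemic trans 8–5′ dehydrodimer dibenzyl ester [benzyl (2S*,3S*)-5-[(E)-3-(benzyloxy)-3-oxoprop-1-enyl]-2-(4-hydroxyphenyl)-2,3-dihydro-1-benzofuran-3-carboxylate], via p-quinone methide 3 (not isolated)
Conditions: Ag2O (0.55 equiv), MeCN, rt, dark, N2
Reagents that add atoms: none
Why: Biomimetic oxidative phenol coupling (8–5′ radical dehydrodimerisation of a p-hydroxycinnamate): Ag2O produces the phenoxyl radical, C8 of one unit bonds to C5′ of a second, rearomatisation gives 3, and 5-exo-trig addition of the new phenol oxygen to the methide carbon closes ring B with the C2 aryl and C3 ester groups on opposite faces to avoid eclipsing, which sets the trans relationship of both stereocentres in racemic form.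

Step 3
Reactants: 4 racemic trans dehydrodimer dibenzyl ester
Product: 5 (2S,3S) enantiomer of the dehydrodimer dibenzyl ester
Conditions: preparative HPLC or SFC, cellulose tris(3,5-dimethylphenylcarbamate) on silica, heptane/iPrOH, rt
Reagents that add atoms: none
Why: Resolution by enantioselective chromatography, routine for trans-2-aryl-2,3-dihydrobenzofuran-3-carboxylate neolignan esters on polysaccharide carbamate phases, fixes the absolute configuration at C2 and C3 at the cheapest point of the route, the wanted antipode being identified by electronic circular dichroism against a computed spectrum.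

Step 4
Reactants: 5 (2S,3S) dehydrodimer dibenzyl ester
Product: 6 benzyl (2S,3S)-5-[(E)-3-(benzyloxy)-3-oxoprop-1-enyl]-2-[4-(methoxymethoxy)phenyl]-2,3-dihydro-1-benzofuran-3-carboxylate
Conditions: MOMCl, iPr2NEt, CH2Cl2, 0 °C → rt
Reagents that add atoms: chloromethyl methyl ether, COCCl
Why: Acetal protection of a phenol by O-alkylation: the hindered amine is too weak to remove C3–H, and masking the para oxygen of ring C blocks phenoxide-driven quinone methide opening of ring B in the organometallic step that follows.

Step 5
Reactants: 6 MOM-protected dibenzyl ester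
Product: 7 (2S,3S)-5-(2-carboxyethyl)-2-[4-(methoxymethoxy)phenyl]-2,3-dihydro-1-benzofuran-3-carboxylic acid
Conditions: H2 (1 atm), 10% Pd/C, EtOAc, rt
Reagents that add atoms: none
Why: Heterogeneous catalytic hydrogenation combined with benzyl ester hydrogenolysis: one neutral operation saturates the C5 acrylate to the CH2CH2 tether and frees both acids, so the beta-aryloxy ester never meets hydroxide, while the cyclic benzylic C2–O1 bond reacts much more slowly and is kept by stopping after uptake of three equivalents of H2.

Step 6
Reactants: 7 saturated diacid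
Product: 9 bis-Weinreb amide [(2S,3S)-N-methoxy-5-{3-[methoxy(methyl)amino]-3-oxopropyl}-2-[4-(methoxymethoxy)phenyl]-N-methyl-2,3-dihydro-1-benzofuran-3-carboxamide], via bis(acyl imidazolide) 8 (not isolated)
Conditions: 1,1′-carbonyldiimidazole (2.4 equiv), THF, rt; then MeONHMe·HCl (3 equiv), rt
Reagents that add atoms: N,O-dimethylhydroxylamine hydrochloride, CNOC.Cl; 1,1′-carbonyldiimidazole, O=C(n1ccnc1)n1ccnc1 (its atoms appear only in 8)
Why: Carbonyldiimidazole-mediated amide coupling: each acid forms an acyl imidazolide with loss of CO2 and the hydroxylamine salt then displaces imidazole, the only base present being imidazole itself, which is too weak to enolise C3.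

Step 7
Reactants: 9 bis-Weinreb amide; 10 ethynylmagnesium bromide
Product: 12 bis-ynone 1-[(2S,3S)-2-[4-(methoxymethoxy)phenyl]-5-(3-oxopent-4-ynyl)-2,3-dihydro-1-benzofuran-3-yl]prop-2-yn-1-one, via bis(bromomagnesium) tetrahedral adduct 11 (not isolated)
Conditions: HC≡CMgBr (0.5 M in THF, 6 equiv), THF, −20 → 0 °C; inverse quench into cold 1 M aq NaHSO4/Et2O
Reagents that add atoms: none
Why: Weinreb ketone synthesis: the small, weakly basic acetylide adds to both amides to give magnesium-chelated tetrahedral adducts that cannot collapse before the quench, so over-addition is excluded and C3–H is spared, and pouring into cold acid protonates the released N,O-dimethylhydroxylamine before it can add to the new ynones.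

Step 8
Reactants: 13 1,1-dimethoxyethene (two equivalents); 14 acetyl chloride
Product: 15 4,4-dimethoxybut-3-en-2-one
Conditions: Et2O, 0 °C → reflux; distillation
Reagents that add atoms: none
Why: C-acylation of a ketene acetal: the nucleophilic CH2 terminus attacks acetyl chloride, the resulting dialkoxycarbenium ion loses a proton to give the push–pull enone, and the second equivalent of 13 absorbs the HCl by collapsing to methyl acetate and chloromethane.

Step 9
Reactants: 15 4,4-dimethoxybut-3-en-2-one
Product: 17 1,1-dimethoxy-3-(trimethylsilyloxy)buta-1,3-diene, via lithium dienolate 16 (not isolated)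
Conditions: LiN(iPr)2 (commercial solution, 1.05 equiv), THF, −78 °C; then TMSCl, −78 °C → rt; pentane filtration, distillation
Reagents that add atoms: chlorotrimethylsilane, C[Si](C)(C)Cl; lithium diisopropylamide, [Li]N(C(C)C)C(C)C (lithium appears only in 16)
Why: Kinetic enolate formation followed by O-silylation (silyl enol ether synthesis): the methyl ketone protons are the only acidic ones, so the cross-conjugated enolate 16 forms cleanly and the hard silicon electrophile is taken up on oxygen.

Step 10
Reactants: 12 bis-ynone; 17 1,1-dimethoxy-3-(trimethylsilyloxy)buta-1,3-diene (two molecules react, six equivalents used)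
Product: 20 1-(4-hydroxy-2-methoxyphenyl)-3-[(2S,3S)-3-(4-hydroxy-2-methoxybenzoyl)-2-[4-(methoxymethoxy)phenyl]-2,3-dihydro-1-benzofuran-5-yl]propan-1-one, via bis(cyclohexadiene) cycloadduct 18 (not isolated), via bis(trimethylsilyl ether) 19 (not isolated)
Conditions: toluene, rt → 60 °C, Ar; concentrate; then 10% aq citric acid, THF/MeOH, rt
Reagents that add atoms: none
Why: Each ethynyl ketone has its largest LUMO coefficient on the terminal carbon and diene 17 has its largest HOMO coefficient on C4 (pushed by the two C1 methoxy groups and the C3 silyloxy group), so a normal-demand, strongly asynchronous Diels–Alder reaction joins C4 to the terminal alkyne carbon and C1 to the acyl-bearing carbon, giving 18. This is the established resorcinol monoether synthesis from 1,1-dialkoxy-3-silyloxybutadienes and acetylenic ketones or esters, here simply run twice within one molecule. Rings D and E each close by an intermolecular [4+2] cycloaddition that makes both of their new sigma bonds, after which the doubly allylic ketal ionises, methanol is lost by 1,4-elimination and the rings aromatise to 19; mild acid then frees the para phenols without touching the MOM acetal. No stereocentre is created, and C2 and C3 are spectators because neither base nor Lewis acid is present. The selectivity needed is regiochemical (methoxy ortho, hydroxyl para to the ketone) and it is secured by the matched polarisation of the two partners, a stepwise Michael/cyclisation variant leading to the same connectivity. Excess diene makes up for the portion destroyed by liberated methanol and pushes the slower, more shielded ynone next to C3 to completion.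

Step 11
Reactants: 20 bis(4-hydroxy-2-methoxyphenyl) diketone
Product: 21 target 1-(2,4-dihydroxyphenyl)-3-[(2S,3S)-3-(2,4-dihydroxybenzoyl)-2-(4-hydroxyphenyl)-2,3-dihydro-1-benzofuran-5-yl]propan-1-one
Conditions: BCl3 (1 M in CH2Cl2, 10 equiv), CH2Cl2, −78 → 0 °C; then THF/1 M aq HCl, 0 °C → rt
Reagents that add atoms: none
Why: Chelation-directed Lewis-acid ether cleavage: BCl3 is held between each ketone oxygen and its ortho methoxy group so that chloride removes only those methyl groups by SN2, the acetal on ring C is cleaved even faster, and at or below 0 °C the ring B ether and the C2 and C3 stereocentres should stay intact.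

Compound list
1 | p-coumaric acid | OC(=O)/C=C/c1ccc(O)cc1 | starting material
2 | benzyl (E)-3-(4-hydroxyphenyl)prop-2-enoate | O=C(OCc1ccccc1)/C=C/c1ccc(O)cc1 | intermediate
3 | p-quinone methide from 8–5′ coupling (racemic at C8, not isolated) | O=C1C=CC(=CC(C(=O)OCc2ccccc2)c2cc(/C=C/C(=O)OCc3ccccc3)ccc2O)C=C1 | intermediate
4 | racemic trans dehydrodimer dibenzyl ester (both enantiomers written) | O=C(OCc1ccccc1)/C=C/c1ccc2c(c1)[C@H](C(=O)OCc1ccccc1)[C@@H](c1ccc(O)cc1)O2.O=C(OCc1ccccc1)/C=C/c1ccc2c(c1)[C@@H](C(=O)OCc1ccccc1)[C@H](c1ccc(O)cc1)O2 | intermediate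
5 | benzyl (2S,3S)-5-[(E)-3-(benzyloxy)-3-oxoprop-1-enyl]-2-(4-hydroxyphenyl)-2,3-dihydro-1-benzofuran-3-carboxylate | O=C(OCc1ccccc1)/C=C/c1ccc2c(c1)[C@H](C(=O)OCc1ccccc1)[C@@H](c1ccc(O)cc1)O2 | intermediate
6 | MOM ether of 5, (2S,3S) | O=C(OCc1ccccc1)/C=C/c1ccc2c(c1)[C@H](C(=O)OCc1ccccc1)[C@@H](c1ccc(OCOC)cc1)O2 | intermediate
7 | (2S,3S)-5-(2-carboxyethyl)-2-[4-(methoxymethoxy)phenyl]-2,3-dihydro-1-benzofuran-3-carboxylic acid | OC(=O)CCc1ccc2c(c1)[C@H](C(=O)O)[C@@H](c1ccc(OCOC)cc1)O2 | intermediate
8 | (2S,3S) bis(acyl imidazolide) of 7 (not isolated) | O=C(CCc1ccc2c(c1)[C@H](C(=O)n1ccnc1)[C@@H](c1ccc(OCOC)cc1)O2)n1ccnc1 | intermediate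
9 | (2S,3S) bis-Weinreb amide | CON(C)C(=O)CCc1ccc2c(c1)[C@H](C(=O)N(C)OC)[C@@H](c1ccc(OCOC)cc1)O2 | intermediate
10 | ethynylmagnesium bromide | C#C[Mg]Br | starting material
11 | bis(bromomagnesium) tetrahedral adduct, (2S,3S) core, hemiaminal carbons undefined (not isolated) | C#CC(O[Mg]Br)(CCc1ccc2c(c1)[C@H](C(O[Mg]Br)(C#C)N(C)OC)[C@@H](c1ccc(OCOC)cc1)O2)N(C)OC | intermediate
12 | trans-(2S,3S) bis-ynone | C#CC(=O)CCc1ccc2c(c1)[C@H](C(=O)C#C)[C@@H](c1ccc(OCOC)cc1)O2 | intermediate
13 | 1,1-dimethoxyethene | C=C(OC)OC | starting material
14 | acetyl chloride | CC(Cl)=O | starting material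
15 | 4,4-dimethoxybut-3-en-2-one | CC(=O)C=C(OC)OC | intermediate
16 | lithium 4,4-dimethoxybuta-1,3-dien-2-olate (not isolated) | [Li]OC(=C)C=C(OC)OC | intermediate
17 | 1,1-dimethoxy-3-(trimethylsilyloxy)buta-1,3-diene | COC(OC)=CC(=C)O[Si](C)(C)C | intermediate
18 | bis(6,6-dimethoxy-4-trimethylsilyloxycyclohexa-1,4-dienyl) diketone, (2S,3S) (not isolated) | O=C(CCc1ccc2c(c1)[C@H](C(=O)C1=CCC(O[Si](C)(C)C)=CC1(OC)OC)[C@@H](c1ccc(OCOC)cc1)O2)C1=CCC(O[Si](C)(C)C)=CC1(OC)OC | intermediate
19 | bis(2-methoxy-4-trimethylsilyloxyphenyl) diketone, (2S,3S) (not isolated) | O=C(CCc1ccc2c(c1)[C@H](C(=O)c1ccc(O[Si](C)(C)C)cc1OC)[C@@H](c1ccc(OCOC)cc1)O2)c1ccc(O[Si](C)(C)C)cc1OC | intermediate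
20 | trans-(2S,3S) bis(4-hydroxy-2-methoxyphenyl) diketone, MOM on ring C | O=C(CCc1ccc2c(c1)[C@H](C(=O)c1ccc(O)cc1OC)[C@@H](c1ccc(OCOC)cc1)O2)c1ccc(O)cc1OC | intermediate
21 | CNP0136359.1, trans-(2S,3S) | O=C(CCc1ccc2c(c1)[C@H](C(=O)c1ccc(O)cc1O)[C@@H](c1ccc(O)cc1)O2)c1ccc(O)cc1O | target

Total step count: 11. Longest linear sequence: 9 (steps 1–7, 10, 11). Steps 8 and 9 prepare the diene in parallel.

Steps most likely to fail

**1. Step 10.**
- What may go wrong: the reaction may stall after the first cycloaddition because the ynone next to C3 is shielded. The terminal ynones may oligomerise on heating. The sequence may stop at the open-chain Michael stage. Liberated methanol may consume the diene.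
- Fallback (the arenes are brought in ready-made instead of being constructed): it sets out from bis-Weinreb amide 9 and comes back at target 21. 4-Bromoresorcinol is capped with MOMCl/iPr2NEt to give 1-bromo-2,4-bis(methoxymethoxy)benzene F1. Magnesium insertion (Mg turnings, LiCl, THF) gives [2,4-bis(methoxymethoxy)phenyl]magnesium bromide F2. Twofold addition of this reagent to 9 at 0 °C (Weinreb ketone synthesis) should give the pentakis(methoxymethyl) ether of the target F3. Methanolic HCl at rt to 40 °C then removes all five acetals to give 21.

**2. Step 7.**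
- What may go wrong: the Grignard reagent may deprotonate C3, with expulsion of the ring B phenoxide and loss of enantiomeric purity. Released N,O-dimethylhydroxylamine may add to the ynones in conjugate fashion during the quench. Addition to the hindered C3 amide may be sluggish.
- Fallback (acyl cross-coupling under neutral conditions instead of carbanion addition): it sets out from diacid 7 and comes back at bis-ynone 12. 1-Chloro-N,N,2-trimethylprop-1-en-1-amine in CH2Cl2 at 0 °C converts 7, without acid or base, into the (2S,3S) bis(acid chloride) F4. This is coupled with tributyl(ethynyl)stannane under PdCl2(PPh3)2 catalysis in THF at rt to 50 °C (acyl Stille coupling) to give 12.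

**3. Step 11.**
- What may go wrong: the Lewis acid may ionise the benzylic C2–O1 bond and scramble C2. Ring B may open by retro-oxa-Michael reaction and reclose through the newly freed ortho hydroxyl of ring D. The liberated methoxymethyl cation may be captured by the electron-rich rings. Demethylation may be incomplete.
- Fallback (no methyl ether is ever installed, so no boron halide is needed): it sets out from bis-ynone 12 and comes back at target 21. Methyl acetoacetate is silylated (TMSCl, Et3N) to methyl 3-(trimethylsilyloxy)but-2-enoate F5. LiN(iPr)2/TMSCl at −78 °C then gives 1-methoxy-1,3-bis(trimethylsilyloxy)buta-1,3-diene F6. Cycloaddition of F6 with 12 under the conditions of step 10 gives the bis(mixed methyl silyl ketal) cycloadduct F7. On protic work-up its ketal carbons collapse with loss of methanol, so the ortho oxygen emerges as free hydroxyl in the MOM-protected bis(2,4-dihydroxyphenyl) diketone F8. Brief treatment with methanolic HCl removes the single acetal to give 21.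

Further compounds
F1 | step 10 | 1-bromo-2,4-bis(methoxymethoxy)benzene | COCOc1ccc(Br)c(OCOC)c1
F2 | step 10 | [2,4-bis(methoxymethoxy)phenyl]magnesium bromide | COCOc1ccc([Mg]Br)c(OCOC)c1
F3 | step 10 | pentakis(methoxymethyl) ether of the target, (2S,3S) | O=C(CCc1ccc2c(c1)[C@H](C(=O)c1ccc(OCOC)cc1OCOC)[C@@H](c1ccc(OCOC)cc1)O2)c1ccc(OCOC)cc1OCOC
F4 | step 7 | (2S,3S) bis(acid chloride) of 7 | O=C(Cl)CCc1ccc2c(c1)[C@H](C(=O)Cl)[C@@H](c1ccc(OCOC)cc1)O2
F5 | step 11 | methyl 3-(trimethylsilyloxy)but-2-enoate | COC(=O)C=C(C)O[Si](C)(C)C
F6 | step 11 | 1-methoxy-1,3-bis(trimethylsilyloxy)buta-1,3-diene | COC(O[Si](C)(C)C)=CC(=C)O[Si](C)(C)C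
F7 | step 11 | bis(mixed methyl silyl ketal) cycloadduct, (2S,3S) core, ketal carbons undefined | O=C(CCc1ccc2c(c1)[C@H](C(=O)C1=CCC(O[Si](C)(C)C)=CC1(OC)O[Si](C)(C)C)[C@@H](c1ccc(OCOC)cc1)O2)C1=CCC(O[Si](C)(C)C)=CC1(OC)O[Si](C)(C)C
F8 | step 11 | MOM-protected bis(2,4-dihydroxyphenyl) diketone, (2S,3S) | O=C(CCc1ccc2c(c1)[C@H](C(=O)c1ccc(O)cc1O)[C@@H](c1ccc(OCOC)cc1)O2)c1ccc(O)cc1O
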